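Compound numbers refer to the steps and to the compound list below.

## Analysis of the target

The target 23 is a flavonol: a 4H-chromen-4-one (rings A and C) with a 3,4-dihydroxyphenyl ring B on C2 and a hydroxyl on C3. Ring A is oxygenated everywhere except C6: a free hydroxyl on C5 (hydrogen-bonded to the C4 carbonyl), a methyl ether on C7 and an acetate on C8, next to the ring oxygen O1. There is no stereocentre, so the problem is regiochemistry and the differentiation of six oxygen atoms, not stereocontrol. The sensitive groups are the aryl acetate (lost to base, nucleophilic alcohols or hydride), the ring B catechol, and the 5,8-dioxygenated ring A, which is a para-hydroquinone derivative and oxidises easily once both oxygens are free. The hard part is that O8 alone must end up acylated while O3, O5, O3' and O4' end up free, so O8 needs its own protecting group from the start and the acetate must go on late. A further difficulty is fusing the pyranone onto the crowded, electron-rich ring A in the right orientation. The strategy rests on one feature of ring A: C8a, which carries O1, has only one hydrogen-bearing ortho neighbour, C4a, because C8 is oxygenated. A three-carbon unit hung on O1 can therefore be handed over only to C4a, and the C3=C4 double bond left behind sits exactly where the C3 hydroxyl and the C4 carbonyl are needed.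

## Retrosynthetic reasoning

**23 from 22.** The four O–benzyl bonds on O3, O5, O3' and O4' are cut last. Hydrogenolysis is neutral and leaves the aryl acetate alone. Because the acetate is already in place in 22, no selective acylation among five hydroxyls is ever needed.

**22 from 21 and 20.** The O8–acetyl bond is cut next. In 21, O8 is the only free hydroxyl, so acetylation needs no selectivity. Phenol 21 comes from 20, where O8 carries a methoxymethyl group that mild acid removes without touching benzyl ethers.

**20 from 19.** The O3–benzyl bond is cut. The C3 hydroxyl only appears when the pyranone is formed, and it would compete with O8 in the acetylation. It is therefore benzylated as soon as it exists and leaves with the other benzyl groups.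

**19 from 17 and 16.** The C3–O and C4–O bonds are traced back to the C3=C4 alkene of chromene 16. Flavonol 19 is the enol tautomer of the 3,4-dione 18, which is diol 17 oxidised twice, and 17 is the dihydroxylation product of 16. The pyranone oxidation level is thus reached late, from an alkene that is inert in the earlier steps. All three stereocentres of 17 disappear in 19, so the facial selectivity of the dihydroxylation does not matter.

**16 from 12 (key disconnection).** The C4–C4a bond is cut. It is the only carbon–carbon bond joining ring A to the rest of the molecule. Opening it leads to the aryl propargyl ether 12, in which C2, C3, C4 and ring B already hang on O1. Making this bond by sigmatropic delivery from O1 needs no acyl or halogen handle on ring A, and the substitution pattern fixes the regiochemistry. The forward reaction must shift the alkyne terminus to C4a, move a hydrogen, and re-close O1 onto C2.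

**12 from 8 and 11.** The O1–C2 ether bond is cut to phenol 8 and the propargylic alcohol 11. A redox condensation joins them under neutral conditions, which matters because the carbinol carbon of 11 is both benzylic and propargylic and ionises easily.

**11 from 9 and 10.** The bond between the carbinol carbon and the alkyne is cut. Adding the acetylide 10 to aldehyde 9 brings in ring B with its two benzyl ethers in one step.

**8 from 5, 4, 2 and 1.** Phenol 8 has four oxygens with four different roles. Its free hydroxyl is traced back to the bromine of 5, the benzyloxy group to phenol 4, that phenol to the formyl group of 2 by oxygen insertion, and the methoxymethyl ether to the single phenol of 1. In 1 the four positions are already distinct (OH, OMe, CHO, Br), so no regioselective mono-protection and no temporary third protecting group is needed; each operation has only one site to react at.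

## Alternatives that were turned down

**Alternative 1: ring C by intramolecular ester olefination.**
- Disconnection: the C2=C3 bond. The precursor is the aryl ester acylphosphorane A2; on heating, its ylide carbon attacks the neighbouring ester carbonyl in an intramolecular Wittig reaction and gives flavone A1.
- For it: it is a reliable ring closure at moderate temperature, and it delivers the C4 carbonyl and the C2=C3 bond at the correct oxidation level directly. On this point it is stronger than the chosen route, which needs two oxidation steps after the ring closure.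
- Against it: A1 has no oxygen on C3, so a separate C3 hydroxylation of an electron-rich, polybenzylated flavone is needed. A2 also requires C-acylation of the tetra-oxygenated ring A, α-halogenation, phosphonium salt and ylide formation and O-aroylation, roughly five operations from phenol 8 against two in the chosen route.
- Comparison: the chosen route gets the C3 oxygen from the same alkene that the ring closure leaves, and uses phenol 8 without any C-acylation.

**Alternative 2: ring A by cyclobutenone ring expansion.**
- Disconnection: the C4a–C5 bond. The 4-acetoxycyclobutenone A4 undergoes thermal four-electron ring opening and six-electron ring closure onto C4a of its pyranone substituent, and tautomerisation gives A3.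
- For it: it is the most convergent plan, and it is stronger than the chosen route in the endgame. A3 already has the acetate on O8 and the free hydroxyl on O5, one hydrogenolysis from 23, with no protecting-group changes on ring A.
- Against it: A4 has to be assembled from a pyranone fragment metallated next to its ring oxygen, which needs its own multistep synthesis and an uncertain metalation. The assembly then requires a regioselective carbonyl addition to an unsymmetrical four-membered ring dione and acylation of a hindered tertiary alkoxide. The ring opening must also turn the acetoxy group outward, and an acetoxy group is a weaker donor than the hydroxyl or silyloxy groups usually relied on for this. Several uncertain steps are stacked before and in the key step.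
- Comparison: the chosen route has a longer endgame, but every step before the key step is standard, and the uncertainty sits in one well-understood thermal cascade.

**Alternative 3: aryne insertion into an arylpropiolic acid.**
- Disconnection: O1–C8a, C4–C4a and O1–C2 in one operation. The fluoride-generated aryne A6 inserts into the C–O bond of acid A7, and intramolecular oxa-Michael closure then gives flavone A5.
- For it: it is the shortest route to a chromone core, under mild conditions, and the methoxy group should direct the carboxylate to the distal aryne carbon. On the speed of core construction it is stronger than the chosen route.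
- Against it: A5 lacks both the C8 and the C3 oxygen and carries two methyl ethers. It would need selective 5-O-demethylation, oxygenation at C8 in competition with C6, and C3 hydroxylation, and none of these is as selective as the steps of the chosen route.
- Comparison: the chosen route carries all four ring A oxygens, already differentiated, from the first step.

Key step: step 7

Remark on the chemistry: the target is achiral, so the chiral intermediates (11–14, 16–18) are handled as racemates. For diol 17 one enantiomer is drawn to show the relative configuration.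

## Route

Step 1
Reactants: 1 3-bromo-4-hydroxy-5-methoxybenzaldehyde (5-bromovanillin)
Product: 2 3-bromo-5-methoxy-4-(methoxymethoxy)benzaldehyde
Conditions: MOMCl, iPr2NEt, CH2Cl2, 0 °C to rt
Reagents that add atoms: chloromethyl methyl ether, COCCl
Why: O-alkylation of the only phenol (methoxymethyl protection); the hindered amine base leaves the aldehyde untouched. The acetal on the future O8 is orthogonal to the benzyl ethers used elsewhere.

Step 2
Reactants: 2 3-bromo-5-methoxy-4-(methoxymethoxy)benzaldehyde
Product: 4 3-bromo-5-methoxy-4-(methoxymethoxy)phenol, via aryl formate 3 (not isolated)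
Conditions: mCPBA, NaHCO3, CH2Cl2, 0 °C to rt; then K2CO3 (cat.), MeOH, rt
Reagents that add atoms: 3-chloroperoxybenzoic acid, OOC(=O)c1cccc(Cl)c1
Why: Baeyer–Villiger (Dakin-type) oxidation; the aryl group, made electron-rich by the para oxygen, should migrate in the Criegee intermediate in preference to hydride and give formate 3, which mild methanolysis cleaves. The bicarbonate buffer protects the acetal, and the bromide and methyl ether are inert to peracid.

Step 3
Reactants: 4 3-bromo-5-methoxy-4-(methoxymethoxy)phenol
Product: 5 5-(benzyloxy)-1-bromo-3-methoxy-2-(methoxymethoxy)benzene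
Conditions: BnBr, K2CO3, DMF, rt
Reagents that add atoms: benzyl bromide, BrCc1ccccc1
Why: Williamson ether synthesis on an unhindered phenoxide. Benzyl is chosen for the future O5 because it survives organolithium, heating to about 190 °C and the acid used later for acetal removal, and leaves by hydrogenolysis.

Step 4
Reactants: 5 5-(benzyloxy)-1-bromo-3-methoxy-2-(methoxymethoxy)benzene
Product: 8 5-(benzyloxy)-3-methoxy-2-(methoxymethoxy)phenol, via aryllithium 6 (not isolated), via dimethyl arylboronate 7 (not isolated)
Conditions: n-BuLi, THF, −78 °C; B(OMe)3, −78 °C to rt; then H2O2, aq. NaOH, 0 °C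
Reagents that add atoms: n-butyllithium, [Li]CCCC; trimethyl borate, COB(OC)OC; hydrogen peroxide, OO
Why: Bromine–lithium exchange is faster at −78 °C than any deprotonation, and the neighbouring acetal oxygen stabilises aryllithium 6. Borylation and the oxidative aryl shift from boron to oxygen are the standard one-flask conversion of an aryl bromide into a phenol, under basic conditions that the acetal tolerates. The lithium of n-butyllithium appears only in 6 and the dimethoxyboryl group of trimethyl borate only in 7, whereas the new phenol oxygen of 8 comes from hydrogen peroxide.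

Step 5
Reactants: 9 3,4-bis(benzyloxy)benzaldehyde; 10 ethynylmagnesium bromide
Product: 11 1-[3,4-bis(benzyloxy)phenyl]prop-2-yn-1-ol (racemic)
Conditions: THF, 0 °C to rt; then sat. aq. NH4Cl
Reagents that add atoms: none
Why: Grignard addition of the acetylide to the aldehyde. The carbinol centre forms as a racemate, which is sufficient because this centre is erased at the flavonol stage.

Step 6
Reactants: 8 5-(benzyloxy)-3-methoxy-2-(methoxymethoxy)phenol; 11 1-[3,4-bis(benzyloxy)phenyl]prop-2-yn-1-ol (racemic)
Product: 12 5-(benzyloxy)-1-{1-[3,4-bis(benzyloxy)phenyl]prop-2-yn-1-yloxy}-3-methoxy-2-(methoxymethoxy)benzene (racemic)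
Conditions: PPh3, DIAD, toluene/THF, 0 °C to rt
Reagents that add atoms: none
Why: Mitsunobu etherification; the phenol protonates the betaine and displaces the oxyphosphonium of the secondary propargylic alcohol by SN2, under neutral conditions that should not ionise the doubly activated carbinol. Configuration is irrelevant because 11 is racemic.

Step 7
Reactants: 12 5-(benzyloxy)-1-{1-[3,4-bis(benzyloxy)phenyl]prop-2-yn-1-yloxy}-3-methoxy-2-(methoxymethoxy)benzene (racemic)
Product: 16 5-(benzyloxy)-2-[3,4-bis(benzyloxy)phenyl]-7-methoxy-8-(methoxymethoxy)-2H-chromene (racemic), via allenyl dienone 13 (not isolated), via ortho-allenylphenol 14 (not isolated), via ortho-quinone methide 15 (not isolated)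
Conditions: PhNEt2 (0.05 M), 185 °C, Ar
Reagents that add atoms: none
Why: This is the thermal Claisen rearrangement of an aryl propargyl ether to a 2H-chromene, a known cascade. A [3,3]-sigmatropic shift bonds the alkyne terminus (C4) to the hydrogen-bearing ortho carbon (C4a) and gives allenyl dienone 13, which enolises to ortho-allenylphenol 14. A 1,5-hydrogen shift from the phenolic O–H to the central allene carbon then gives the 1-oxatriene 15, with the side chain held cis to the carbonyl by the cyclic transition state. Ring C, a six-membered pyran, closes by thermally allowed disrotatory oxa-6π electrocyclisation, O1 bonding to the aryl-bearing C2. No new stereocentre has to be controlled: C2 is regenerated as a racemate and disappears in step 9. The selectivity needed is regiochemical, and ring A secures it, because of the two carbons ortho to the ether oxygen only C4a carries hydrogen. A shift to the oxygen-bearing C8 gives a dienone that cannot enolise and mainly reverts to 12; its only other outlet is a second [3,3] shift to the free para carbon C6, and the amine solvent speeds the enolisation of 13 so that the productive channel should drain the equilibrium first. The four donor oxygens of ring A and the aryl group on the propargylic carbon should lower the barrier of the first shift.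

Step 8
Reactants: 16 5-(benzyloxy)-2-[3,4-bis(benzyloxy)phenyl]-7-methoxy-8-(methoxymethoxy)-2H-chromene (racemic)
Product: 17 rac-(2R,3S,4S)-5-(benzyloxy)-2-[3,4-bis(benzyloxy)phenyl]-7-methoxy-8-(methoxymethoxy)-3,4-dihydro-2H-chromene-3,4-diol (2,3-trans-3,4-cis)
Conditions: OsO4 (cat.), NMO, acetone/THF/H2O, rt
Reagents that add atoms: N-methylmorpholine N-oxide, C[N+]1([O-])CCOCC1; water, O; OsO4, O=[Os](=O)(=O)=O
Why: Osmium-catalysed syn-dihydroxylation of the electron-rich cis-styrenyl alkene with NMO as reoxidant; in the net equation one oxygen comes from the N-oxide and one from water, both relayed through the oxo ligands of the catalytic OsO4. OsO4 should add to the face away from the C2 aryl group and give the 2,3-trans-3,4-cis diol, but the relative configuration has no consequence because all three centres are removed in step 9.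

Step 9
Reactants: 17 rac-(2R,3S,4S)-5-(benzyloxy)-2-[3,4-bis(benzyloxy)phenyl]-7-methoxy-8-(methoxymethoxy)-3,4-dihydro-2H-chromene-3,4-diol
Product: 19 5-(benzyloxy)-2-[3,4-bis(benzyloxy)phenyl]-3-hydroxy-7-methoxy-8-(methoxymethoxy)-4H-chromen-4-one, via flavan-3,4-dione 18 (not isolated)
Conditions: IBX (3 equiv), DMSO, 25 to 45 °C
Reagents that add atoms: none
Why: IBX oxidises 1,2-diols to 1,2-diketones without C–C cleavage; both carbinols should be oxidised, the benzylic C4–OH first. Dione 18 has an acidic C2–H and should enolise spontaneously to the 3-hydroxypyranone, driven by formation of the aromatic 4H-chromen-4-one.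

Step 10
Reactants: 19 5-(benzyloxy)-2-[3,4-bis(benzyloxy)phenyl]-3-hydroxy-7-methoxy-8-(methoxymethoxy)-4H-chromen-4-one
Product: 20 3,5-bis(benzyloxy)-2-[3,4-bis(benzyloxy)phenyl]-7-methoxy-8-(methoxymethoxy)-4H-chromen-4-one
Conditions: BnBr, K2CO3, DMF, 50 °C
Reagents that add atoms: benzyl bromide, BrCc1ccccc1
Why: Williamson benzylation of the acidic enolic 3-hydroxyl, the only free OH in 19. It has to be masked so that O8 is the only hydroxyl free at the acetylation.

Step 11
Reactants: 20 3,5-bis(benzyloxy)-2-[3,4-bis(benzyloxy)phenyl]-7-methoxy-8-(methoxymethoxy)-4H-chromen-4-one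
Product: 21 3,5-bis(benzyloxy)-2-[3,4-bis(benzyloxy)phenyl]-8-hydroxy-7-methoxy-4H-chromen-4-one
Conditions: 3 M aq. HCl, MeOH/THF, 50 °C
Reagents that add atoms: none
Why: Acid-catalysed acetal exchange with methanol cleaves the methoxymethyl ether under conditions that aryl benzyl ethers and the flavone should tolerate, and frees O8 alone.

Step 12
Reactants: 21 3,5-bis(benzyloxy)-2-[3,4-bis(benzyloxy)phenyl]-8-hydroxy-7-methoxy-4H-chromen-4-one
Product: 22 3,5-bis(benzyloxy)-2-[3,4-bis(benzyloxy)phenyl]-7-methoxy-4-oxo-4H-chromen-8-yl acetate
Conditions: Ac2O, pyridine, DMAP (cat.), CH2Cl2, 0 °C to rt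
Reagents that add atoms: acetic anhydride, CC(=O)OC(C)=O
Why: DMAP-catalysed acylation of the single free phenol; the two ortho substituents slow it but should not prevent it.

Step 13
Reactants: 22 3,5-bis(benzyloxy)-2-[3,4-bis(benzyloxy)phenyl]-7-methoxy-4-oxo-4H-chromen-8-yl acetate
Product: 23 2-(3,4-dihydroxyphenyl)-3,5-dihydroxy-7-methoxy-4-oxo-4H-chromen-8-yl acetate (gossypetin 7-methyl ether 8-acetate)
Conditions: H2 (1 atm), Pd/C (10%), EtOAc/THF, rt
Reagents that add atoms: none
Why: Hydrogenolysis of the four benzyl ethers under neutral, aprotic conditions should leave the aryl acetate and the aromatic pyranone untouched. The acetyl group has no free neighbouring hydroxyl to migrate to, since its neighbours are the methyl ether on C7 and the ring oxygen O1.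

## Compound list

1 | 3-bromo-4-hydroxy-5-methoxybenzaldehyde (5-bromovanillin) | COc1cc(C=O)cc(Br)c1O | starting material
2 | 3-bromo-5-methoxy-4-(methoxymethoxy)benzaldehyde | COCOc1c(Br)cc(C=O)cc1OC | intermediate
3 | 3-bromo-5-methoxy-4-(methoxymethoxy)phenyl formate | COCOc1c(Br)cc(OC=O)cc1OC | intermediate
4 | 3-bromo-5-methoxy-4-(methoxymethoxy)phenol | COCOc1c(Br)cc(O)cc1OC | intermediate
5 | 5-(benzyloxy)-1-bromo-3-methoxy-2-(methoxymethoxy)benzene | COCOc1c(Br)cc(OCc2ccccc2)cc1OC | intermediate
6 | [5-(benzyloxy)-3-methoxy-2-(methoxymethoxy)phenyl]lithium | COCOc1c([Li])cc(OCc2ccccc2)cc1OC | intermediate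
7 | dimethyl [5-(benzyloxy)-3-methoxy-2-(methoxymethoxy)phenyl]boronate | COCOc1c(B(OC)OC)cc(OCc2ccccc2)cc1OC | intermediate
8 | 5-(benzyloxy)-3-methoxy-2-(methoxymethoxy)phenol | COCOc1c(O)cc(OCc2ccccc2)cc1OC | intermediate
9 | 3,4-bis(benzyloxy)benzaldehyde | O=Cc1ccc(OCc2ccccc2)c(OCc2ccccc2)c1 | starting material
10 | ethynylmagnesium bromide | C#C[Mg]Br | starting material
11 | 1-[3,4-bis(benzyloxy)phenyl]prop-2-yn-1-ol (racemic) | C#CC(O)c1ccc(OCc2ccccc2)c(OCc2ccccc2)c1 | intermediate
12 | 5-(benzyloxy)-1-{1-[3,4-bis(benzyloxy)phenyl]prop-2-yn-1-yloxy}-3-methoxy-2-(methoxymethoxy)benzene (racemic) | C#CC(Oc1cc(OCc2ccccc2)cc(OC)c1OCOC)c1ccc(OCc2ccccc2)c(OCc2ccccc2)c1 | intermediate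
13 | 5-(benzyloxy)-6-{3-[3,4-bis(benzyloxy)phenyl]propa-1,2-dien-1-yl}-3-methoxy-2-(methoxymethoxy)cyclohexa-2,4-dien-1-one (racemic, mixture of diastereomers) | O=C1C(OCOC)=C(OC)C=C(OCc2ccccc2)C1C=C=Cc1ccc(OCc2ccccc2)c(OCc2ccccc2)c1 | intermediate
14 | 3-(benzyloxy)-2-{3-[3,4-bis(benzyloxy)phenyl]propa-1,2-dien-1-yl}-5-methoxy-6-(methoxymethoxy)phenol (racemic allene) | Oc1c(OCOC)c(OC)cc(OCc2ccccc2)c1C=C=Cc1ccc(OCc2ccccc2)c(OCc2ccccc2)c1 | intermediate
15 | (6Z)-5-(benzyloxy)-6-{(2E)-3-[3,4-bis(benzyloxy)phenyl]prop-2-en-1-ylidene}-3-methoxy-2-(methoxymethoxy)cyclohexa-2,4-dien-1-one | O=C1C(OCOC)=C(OC)C=C(OCc2ccccc2)/C1=C/C=C/c1ccc(OCc2ccccc2)c(OCc2ccccc2)c1 | intermediate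
16 | 5-(benzyloxy)-2-[3,4-bis(benzyloxy)phenyl]-7-methoxy-8-(methoxymethoxy)-2H-chromene (racemic) | COCOc1c(OC)cc(OCc2ccccc2)c2C=CC(c3ccc(OCc4ccccc4)c(OCc4ccccc4)c3)Oc12 | intermediate
17 | rac-(2R,3S,4S)-5-(benzyloxy)-2-[3,4-bis(benzyloxy)phenyl]-7-methoxy-8-(methoxymethoxy)-3,4-dihydro-2H-chromene-3,4-diol (one enantiomer drawn) | COCOc1c(OC)cc(OCc2ccccc2)c2c1O[C@H](c1ccc(OCc3ccccc3)c(OCc3ccccc3)c1)[C@@H](O)[C@H]2O | intermediate
18 | 5-(benzyloxy)-2-[3,4-bis(benzyloxy)phenyl]-7-methoxy-8-(methoxymethoxy)-2H-chromene-3,4-dione (racemic) | COCOc1c(OC)cc(OCc2ccccc2)c2C(=O)C(=O)C(c3ccc(OCc4ccccc4)c(OCc4ccccc4)c3)Oc12 | intermediate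
19 | 5-(benzyloxy)-2-[3,4-bis(benzyloxy)phenyl]-3-hydroxy-7-methoxy-8-(methoxymethoxy)-4H-chromen-4-one | COCOc1c(OC)cc(OCc2ccccc2)c2c(=O)c(O)c(-c3ccc(OCc4ccccc4)c(OCc4ccccc4)c3)oc12 | intermediate
20 | 3,5-bis(benzyloxy)-2-[3,4-bis(benzyloxy)phenyl]-7-methoxy-8-(methoxymethoxy)-4H-chromen-4-one | COCOc1c(OC)cc(OCc2ccccc2)c2c(=O)c(OCc3ccccc3)c(-c3ccc(OCc4ccccc4)c(OCc4ccccc4)c3)oc12 | intermediate
21 | 3,5-bis(benzyloxy)-2-[3,4-bis(benzyloxy)phenyl]-8-hydroxy-7-methoxy-4H-chromen-4-one | COc1cc(OCc2ccccc2)c2c(=O)c(OCc3ccccc3)c(-c3ccc(OCc4ccccc4)c(OCc4ccccc4)c3)oc2c1O | intermediate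
22 | 3,5-bis(benzyloxy)-2-[3,4-bis(benzyloxy)phenyl]-7-methoxy-4-oxo-4H-chromen-8-yl acetate | COc1cc(OCc2ccccc2)c2c(=O)c(OCc3ccccc3)c(-c3ccc(OCc4ccccc4)c(OCc4ccccc4)c3)oc2c1OC(C)=O | intermediate
23 | 2-(3,4-dihydroxyphenyl)-3,5-dihydroxy-7-methoxy-4-oxo-4H-chromen-8-yl acetate (gossypetin 7-methyl ether 8-acetate) | COc1cc(O)c2c(=O)c(O)c(-c3ccc(O)c(O)c3)oc2c1OC(C)=O | target

## Step count and risks

Total step count: 13. Longest linear sequence: 12 steps (steps 1–4 and 6–13, from 1 to 23); step 5 is a one-step side branch.

**Step 7 (key step).** Three processes may compete at 185 °C.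
- Heterolysis of the benzylic and propargylic C–O bond, which the dialkoxyphenyl group assists, returning phenol 8 and oligomers of the alkyne.
- Leakage through the oxygen-bearing ortho carbon followed by a second [3,3] shift to the free para carbon C6.
- Electrocyclic ring opening of the 2-aryl-2H-chromene on prolonged heating, with hydrogen shifts to isomeric flavenes.

The fallback changes the mechanism but not the disconnection. Ether 12 is treated at room temperature with the cationic monovalent gold catalyst Ph3PAuNTf2 in CH2Cl2. π-Activation of the terminal alkyne and 6-endo-dig attack by the hydrogen-bearing ortho carbon (intramolecular hydroarylation) should give chromene 16 directly, without breaking the O1–C2 bond. This sets out from 12 and rejoins the route at 16; no new compound is made on this way (F0).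

**Step 6.** The betaine may ionise the doubly activated alcohol instead of displacing it cleanly. That would lead to attack at the alkyne terminus, C-alkylation of the electron-rich phenol, or alkylation of the hydrazide when the ortho-substituted phenol is slow. The fallback sets out from 11. Acetylation with Ac2O and pyridine gives 1-[3,4-bis(benzyloxy)phenyl]prop-2-yn-1-yl acetate F1. F1 is then coupled with phenol 8 by copper-catalysed propargylic substitution, using Cu(MeCN)4PF6 (a monovalent copper source), an achiral 2,6-bis(oxazolinyl)pyridine ligand and iPr2NEt in MeOH at −10 °C. The copper acetylide loses acetate, and the resulting copper allenylidene is attacked by the phenoxide at the former carbinol carbon. The sequence rejoins the route at 12.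

**Step 9.** Three things may go wrong: cleavage of the glycol C3–C4 bond, a stop at the hydroxy ketone stage, or further oxidation of the product enol by excess oxidant. The fallback sets out from 17 and separates the two oxidations. DDQ in dioxane at room temperature should dehydrogenate only the doubly activated benzylic C4 carbinol, by hydride abstraction, and give rac-(2R,3R)-5-(benzyloxy)-2-[3,4-bis(benzyloxy)phenyl]-3-hydroxy-7-methoxy-8-(methoxymethoxy)-2,3-dihydro-4H-chromen-4-one F2. Dess–Martin periodinane buffered with NaHCO3 in CH2Cl2 then oxidises the remaining α-hydroxy ketone to dione 18, which tautomerises. The sequence rejoins the route at 19.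

**Step 11.** The acid may also remove the 5-O-benzyl group, whose cleavage is assisted by the peri carbonyl, so that a mixture of mono- and bis-deprotected material results. The fallback accepts this loss and uses it.
- From 20, concentrated HCl in AcOH at 50 °C under argon removes both the methoxymethyl and the 5-O-benzyl group and gives 3-(benzyloxy)-2-[3,4-bis(benzyloxy)phenyl]-5,8-dihydroxy-7-methoxy-4H-chromen-4-one F3.
- One equivalent of Ac2O in pyridine at 0 °C should acetylate only O8, because the 5-hydroxyl is tied up in the hydrogen bond to the C4 carbonyl. This gives 8-acetoxy-3-(benzyloxy)-2-[3,4-bis(benzyloxy)phenyl]-5-hydroxy-7-methoxy-4H-chromen-4-one F4, the same structure as A3.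
- Hydrogenolysis (H2, Pd/C, EtOAc/THF) then rejoins the route at 23.

F3 is a para-hydroquinone and must be kept from air.

**Step 13.** Debenzylation may stall at the hindered 3-O-benzyl ether as the catechol product binds to the catalyst. On long exposure the C2=C3 bond may be partly saturated or the acetate solvolysed. The fallback replaces hydrogenolysis by Lewis-acid dealkylation: from 22, BCl3 with pentamethylbenzene as cation scavenger in CH2Cl2 at −78 °C should cleave the aryl benzyl ethers and spare the aryl acetate. It rejoins the route at 23; no new compound is made on this way (F0).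

## Further compounds

F0 | step 7 | none | none
F1 | step 6 | 1-[3,4-bis(benzyloxy)phenyl]prop-2-yn-1-yl acetate (racemic) | C#CC(OC(C)=O)c1ccc(OCc2ccccc2)c(OCc2ccccc2)c1
F2 | step 9 | rac-(2R,3R)-5-(benzyloxy)-2-[3,4-bis(benzyloxy)phenyl]-3-hydroxy-7-methoxy-8-(methoxymethoxy)-2,3-dihydro-4H-chromen-4-one (one enantiomer drawn) | COCOc1c(OC)cc(OCc2ccccc2)c2c1O[C@H](c1ccc(OCc3ccccc3)c(OCc3ccccc3)c1)[C@@H](O)C2=O
F3 | step 11 | 3-(benzyloxy)-2-[3,4-bis(benzyloxy)phenyl]-5,8-dihydroxy-7-methoxy-4H-chromen-4-one | COc1cc(O)c2c(=O)c(OCc3ccccc3)c(-c3ccc(OCc4ccccc4)c(OCc4ccccc4)c3)oc2c1O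
F4 | step 11 | 8-acetoxy-3-(benzyloxy)-2-[3,4-bis(benzyloxy)phenyl]-5-hydroxy-7-methoxy-4H-chromen-4-one | COc1cc(O)c2c(=O)c(OCc3ccccc3)c(-c3ccc(OCc4ccccc4)c(OCc4ccccc4)c3)oc2c1OC(C)=O
F0 | step 13 | none | none
A1 | alternative 1 | 5-(benzyloxy)-2-[3,4-bis(benzyloxy)phenyl]-7-methoxy-8-(methoxymethoxy)-4H-chromen-4-one | COCOc1c(OC)cc(OCc2ccccc2)c2c(=O)cc(-c3ccc(OCc4ccccc4)c(OCc4ccccc4)c3)oc12
A2 | alternative 1 | 3-(benzyloxy)-5-methoxy-6-(methoxymethoxy)-2-[2-(triphenyl-λ5-phosphanylidene)acetyl]phenyl 3,4-bis(benzyloxy)benzoate | COCOc1c(OC)cc(OCc2ccccc2)c(C(=O)C=P(c2ccccc2)(c2ccccc2)c2ccccc2)c1OC(=O)c1ccc(OCc2ccccc2)c(OCc2ccccc2)c1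
A3 | alternative 2 | 8-acetoxy-3-(benzyloxy)-2-[3,4-bis(benzyloxy)phenyl]-5-hydroxy-7-methoxy-4H-chromen-4-one | COc1cc(O)c2c(=O)c(OCc3ccccc3)c(-c3ccc(OCc4ccccc4)c(OCc4ccccc4)c3)oc2c1OC(C)=O
A4 | alternative 2 | 1-{5-(benzyloxy)-6-[3,4-bis(benzyloxy)phenyl]-4-oxo-4H-pyran-2-yl}-2-methoxy-4-oxocyclobut-2-en-1-yl acetate (racemic) | CC(=O)OC1(c2cc(=O)c(OCc3ccccc3)c(-c3ccc(OCc4ccccc4)c(OCc4ccccc4)c3)o2)C(OC)=CC1=O
A5 | alternative 3 | 2-[3,4-bis(benzyloxy)phenyl]-5,7-dimethoxy-4H-chromen-4-one | COc1cc(OC)c2c(=O)cc(-c3ccc(OCc4ccccc4)c(OCc4ccccc4)c3)oc2c1
A6 | alternative 3 | 3,5-dimethoxybenzyne (1,2-didehydro-3,5-dimethoxybenzene) | COC1=CC(OC)=CC#C1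
A7 | alternative 3 | 3-[3,4-bis(benzyloxy)phenyl]prop-2-ynoic acid | OC(=O)C#Cc1ccc(OCc2ccccc2)c(OCc2ccccc2)c1
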